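Variabilin is cut at the C18–C20 single bond, between the methyl-bearing allylic stereocentre and the exocyclic CH of the alkylidene tetronate ring. The key step exploits two features. C20 is the sp2 terminus of the exocyclic C20=C21 enol-ether bond of the butenolide ring and can hold bromine in fixed Z geometry. C18, flanked only by carbon, can be stored as a configurationally defined C–B bond that is absent from the target. The (S)-secondary pinacol boronic ester carrying the whole furyl-diene chain is activated with t-BuLi, passed to zinc with retention and coupled under palladium catalysis with the (Z)-bromomethylene O-methyl tetronate. Both stereoelements are transferred in one fragment union.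

Key step: step 12

Remark: positions follow the usual sesterterpene numbering (C18 stereocentre, C19 its methyl, C20 exocyclic CH, C21–C24 tetronate ring carbons); ethyl 2,4,6-triisopropylbenzoate and (+)-sparteine are taken as purchasable.

Step 1
Reactants: 1 geranyl acetate
Product: 2 (2E,6E)-8-hydroxy-3,7-dimethylocta-2,6-dien-1-yl acetate
Conditions: SeO2 (10 mol%), salicylic acid (10 mol%), t-BuOOH, CH2Cl2, rt
Reagents that add atoms: tert-butyl hydroperoxide, CC(C)(C)OO
Why: Riley-type allylic oxidation (ene reaction, then [2,3]-sigmatropic shift) should pick the electron-richer distal trisubstituted alkene, the one next to the acetate being deactivated, and should give the E-allylic alcohol.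

Step 2
Reactants: 3 furan-3-ylmethanol
Product: 4 3-(chloromethyl)furan
Conditions: SOCl2, pyridine, Et2O, 0 °C
Reagents that add atoms: thionyl chloride, O=S(Cl)Cl
Why: Chlorodehydroxylation through the chlorosulfite (SN2 by chloride), with pyridine taking up HCl so that the acid-sensitive furan should survive; 4 is used at once.

Step 3
Reactants: 4 3-(chloromethyl)furan; 2 (2E,6E)-8-hydroxy-3,7-dimethylocta-2,6-dien-1-yl acetate
Product: 6 (2E,6E)-9-(furan-3-yl)-2,6-dimethylnona-2,6-dien-1-ol, via furan-3-ylmethylmagnesium chloride 5 (not isolated)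
Conditions: Mg, THF, 0 °C to rt; then 2 (0.4 equiv), Li2CuCl4 (5 mol%), THF, −78 to 0 °C; aq NH4Cl
Reagents that add atoms: none
Why: Copper-catalysed cross-coupling of a Grignard reagent with an allylic acetate, in which the first equivalent of 5 only deprotonates the free hydroxyl and the second displaces acetate at the primary carbon (the other allyl terminus is fully substituted), so the E geometry should be kept.

Step 4
Reactants: 6 (2E,6E)-9-(furan-3-yl)-2,6-dimethylnona-2,6-dien-1-ol
Product: 7 3-[(3E,7E)-9-bromo-4,8-dimethylnona-3,7-dien-1-yl]furan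
Conditions: CBr4, PPh3, CH2Cl2, −20 to 0 °C
Reagents that add atoms: carbon tetrabromide, BrC(Br)(Br)Br
Why: Appel reaction, a neutral SN2 bromination through the alkoxyphosphonium salt that should avoid allylic transposition and spare the furan and the alkenes.

Step 5
Reactants: 7 3-[(3E,7E)-9-bromo-4,8-dimethylnona-3,7-dien-1-yl]furan
Product: 8 3-[(3E,7E)-4,8-dimethylundeca-3,7,10-trien-1-yl]furan
Conditions: CH2=CHMgBr, CuI (10 mol%), THF, −30 to 0 °C
Reagents that add atoms: vinylmagnesium bromide, C=C[Mg]Br
Why: Copper-catalysed cross-coupling of a vinyl Grignard reagent with an allylic bromide should take place at the unhindered primary carbon and give the skipped diene with the E-alkene untouched.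

Step 6
Reactants: 8 3-[(3E,7E)-4,8-dimethylundeca-3,7,10-trien-1-yl]furan
Product: 9 2-[(4E,8E)-11-(furan-3-yl)-4,8-dimethylundeca-4,8-dien-1-yl]-4,4,5,5-tetramethyl-1,3,2-dioxaborolane
Conditions: pinacolborane, [Ir(cod)Cl]2 (1.5 mol%), dppm (3 mol%), CH2Cl2, rt
Reagents that add atoms: pinacolborane, CC1(C)OBOC1(C)C
Why: Iridium-catalysed anti-Markovnikov hydroboration should address only the monosubstituted alkene, the trisubstituted alkenes and the furan being too hindered or unreactive.

Step 7
Reactants: 10 ethyl 2,4,6-triisopropylbenzoate; 9 2-[(4E,8E)-11-(furan-3-yl)-4,8-dimethylundeca-4,8-dien-1-yl]-4,4,5,5-tetramethyl-1,3,2-dioxaborolane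
Product: 13 2-[(2S,6E,10E)-13-(furan-3-yl)-6,10-dimethyltrideca-6,10-dien-2-yl]-4,4,5,5-tetramethyl-1,3,2-dioxaborolane, via lithiated benzoate 11 (not isolated), via boronate complex 12 (not isolated)
Conditions: 10 (1.4 equiv), s-BuLi (1.3 equiv), (+)-sparteine (1.3 equiv), Et2O, −78 °C, 5 h; then 9, −78 °C, 1 h; then 35 °C; aq NH4Cl
Reagents that add atoms: none
Why: Lithiation–borylation, in which (+)-sparteine-directed deprotonation removes the pro-R hydrogen to give the R-configured carbenoid 11, borylation proceeds with retention, and the primary alkyl group of 12 migrates from boron to carbon with inversion (Matteson-type 1,2-metalate rearrangement, benzoate as leaving group), which sets C18 as S.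

Step 8
Reactants: 14 ethyl 2-methyl-3-oxopentanoate
Product: 16 4-hydroxy-3,5-dimethylfuran-2(5H)-one (racemic 3,5-dimethyltetronic acid), via 4-bromo keto ester 15 (not isolated)
Conditions: Br2 (1.0 equiv), CHCl3, 0 °C to rt; concentrate; neat, 120 °C
Reagents that add atoms: none
Why: Bromination, HBr-mediated equilibration to the 4-bromo keto ester and thermal lactonisation with loss of bromoethane is the classical tetronic acid synthesis; the racemic C5 centre is erased in step 10.

Step 9
Reactants: 16 4-hydroxy-3,5-dimethylfuran-2(5H)-one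
Product: 17 4-methoxy-3,5-dimethylfuran-2(5H)-one (racemic)
Conditions: Me2SO4, K2CO3, acetone, reflux
Reagents that add atoms: dimethyl sulfate, COS(=O)(=O)OC
Why: O-alkylation of the tetronate anion (a vinylogous carboxylate) with the hard electrophile dimethyl sulfate should give the 4-methoxy vinylogous ester.

Step 10
Reactants: 17 4-methoxy-3,5-dimethylfuran-2(5H)-one
Product: 19 4-methoxy-3-methyl-5-methylidenefuran-2(5H)-one, via tertiary bromide 18 (not isolated)
Conditions: NBS (1.0 equiv), AIBN (cat.), PhCF3, reflux; filter; then Et3N, CH2Cl2, 0 °C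
Reagents that add atoms: none
Why: Wohl–Ziegler bromination should take the tertiary C5–H, which gives an allylic, oxygen-stabilised radical (the ring position is also the one attacked in simple 3-methylbutenolides), and the tertiary bromide then loses HBr towards its only β-hydrogens, those of the methyl group.

Step 11
Reactants: 19 4-methoxy-3-methyl-5-methylidenefuran-2(5H)-one
Product: 21 (5Z)-5-(bromomethylidene)-4-methoxy-3-methylfuran-2(5H)-one, via dibromide 20 (not isolated)
Conditions: Br2, CH2Cl2, −20 °C; then Et3N, 0 °C to rt
Reagents that add atoms: bromine, BrBr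
Why: Bromine addition to the electron-rich exocyclic enol-ether alkene followed by dehydrobromination is the standard entry to bromomethylene butenolides and should give the Z isomer, because the E isomer would press bromine against the C4 methoxy group.

Step 12
Reactants: 13 2-[(2S,6E,10E)-13-(furan-3-yl)-6,10-dimethyltrideca-6,10-dien-2-yl]-4,4,5,5-tetramethyl-1,3,2-dioxaborolane; 21 (5Z)-5-(bromomethylidene)-4-methoxy-3-methylfuran-2(5H)-one
Product: 24 (5Z)-5-[(2S,6E,10E)-13-(furan-3-yl)-2,6,10-trimethyltrideca-6,10-dien-1-ylidene]-4-methoxy-3-methylfuran-2(5H)-one (O-methylvariabilin), via tert-butyl boronate complex 22 (not isolated), via secondary alkylzinc chloride 23 (not isolated)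
Conditions: 13, t-BuLi (1.05 equiv), THF, −78 °C to rt; ZnCl2 (1.1 equiv), THF, rt; then 21, Pd(OAc)2 (5 mol%), CPhos (10 mol%), THF, rt
Reagents that add atoms: none
Why: t-BuLi adds to the boron of 13 to give the tetracoordinate boronate 22, whose secondary C18–B bond is handed to ZnCl2 through a closed, front-side (retentive SE2) transition state while the bulky tert-butyl group stays on boron, giving the configurationally stable alkylzinc 23; zerovalent palladium inserts into the C20–Br bond of 21 with retention of the Z geometry, 23 transmetalates to the divalent alkenylpalladium bromide with retention, and reductive elimination forges C18–C20. The closest known reaction types are the stereoretentive boron-to-zinc transmetalation of t-BuLi-activated secondary pinacol boronic esters and the Negishi coupling of chiral secondary alkylzinc reagents with alkenyl halides, and bromomethylene butenolides are established partners in palladium-catalysed couplings. No ring is closed. No new stereocentre is created: C18 (set in step 7) is carried through three retentive events to the S configuration of the target, and the C20=C21 geometry is that of 21. The step needs reductive elimination to outrun β-hydride elimination and re-insertion (which would walk palladium to C19 or C17), which the bulky, electron-rich biaryl phosphine CPhos and the electron-poor alkenyl ligand should secure. It also needs chemoselectivity for the C–Br bond over the lactone and vinylogous ester carbonyl, which the low nucleophilicity of the organozinc secures, the furan ring and both trisubstituted alkenes being spectators.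

Step 13
Reactants: 24 O-methylvariabilin
Product: 25 variabilin, (5Z)-5-[(2S,6E,10E)-13-(furan-3-yl)-2,6,10-trimethyltrideca-6,10-dien-1-ylidene]-4-hydroxy-3-methylfuran-2(5H)-one
Conditions: NaSEt, DMF, rt to 50 °C; then 1 M HCl, 0 °C
Reagents that add atoms: none
Why: SN2 demethylation of the vinylogous methyl ester by the soft thiolate releases the stabilised tetronate anion, which is protonated on work-up; the base is too weak to remove the C18 hydrogen, and any reversible conjugate addition should return to the more stable Z-alkene.

Compound list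
1 | geranyl acetate | CC(C)=CCC/C(C)=C/COC(C)=O | starting material
2 | (2E,6E)-8-hydroxy-3,7-dimethylocta-2,6-dien-1-yl acetate | OC/C(C)=C/CC/C(C)=C/COC(C)=O | intermediate
3 | furan-3-ylmethanol | OCc1ccoc1 | starting material
4 | 3-(chloromethyl)furan | ClCc1ccoc1 | intermediate
5 | furan-3-ylmethylmagnesium chloride | Cl[Mg]Cc1ccoc1 | intermediate
6 | (2E,6E)-9-(furan-3-yl)-2,6-dimethylnona-2,6-dien-1-ol | OC/C(C)=C/CC/C(C)=C/CCc1ccoc1 | intermediate
7 | 3-[(3E,7E)-9-bromo-4,8-dimethylnona-3,7-dien-1-yl]furan | BrC/C(C)=C/CC/C(C)=C/CCc1ccoc1 | intermediate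
8 | 3-[(3E,7E)-4,8-dimethylundeca-3,7,10-trien-1-yl]furan | C=CC/C(C)=C/CC/C(C)=C/CCc1ccoc1 | intermediate
9 | 2-[(4E,8E)-11-(furan-3-yl)-4,8-dimethylundeca-4,8-dien-1-yl]-4,4,5,5-tetramethyl-1,3,2-dioxaborolane | CC1(C)OB(CCC/C(C)=C/CC/C(C)=C/CCc2ccoc2)OC1(C)C | intermediate
10 | ethyl 2,4,6-triisopropylbenzoate | CCOC(=O)c1c(C(C)C)cc(C(C)C)cc1C(C)C | starting material
11 | (R)-1-lithioethyl 2,4,6-triisopropylbenzoate ((+)-sparteine complex) | [Li][C@H](C)OC(=O)c1c(C(C)C)cc(C(C)C)cc1C(C)C | intermediate
12 | lithium boronate complex of 9 and 11 | [Li+].CC1(C)O[B-](CCC/C(C)=C/CC/C(C)=C/CCc2ccoc2)(OC1(C)C)[C@H](C)OC(=O)c1c(C(C)C)cc(C(C)C)cc1C(C)C | intermediate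
13 | 2-[(2S,6E,10E)-13-(furan-3-yl)-6,10-dimethyltrideca-6,10-dien-2-yl]-4,4,5,5-tetramethyl-1,3,2-dioxaborolane | CC1(C)OB(OC1(C)C)[C@@H](C)CCC/C(C)=C/CC/C(C)=C/CCc1ccoc1 | intermediate
14 | ethyl 2-methyl-3-oxopentanoate | CCC(=O)C(C)C(=O)OCC | starting material
15 | ethyl 4-bromo-2-methyl-3-oxopentanoate (stereoisomer mixture) | CC(Br)C(=O)C(C)C(=O)OCC | intermediate
16 | 4-hydroxy-3,5-dimethylfuran-2(5H)-one (racemic) | CC1OC(=O)C(C)=C1O | intermediate
17 | 4-methoxy-3,5-dimethylfuran-2(5H)-one (racemic) | COC1=C(C)C(=O)OC1C | intermediate
18 | 5-bromo-4-methoxy-3,5-dimethylfuran-2(5H)-one (racemic) | COC1=C(C)C(=O)OC1(C)Br | intermediate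
19 | 4-methoxy-3-methyl-5-methylidenefuran-2(5H)-one | COC1=C(C)C(=O)OC1=C | intermediate
20 | 5-bromo-5-(bromomethyl)-4-methoxy-3-methylfuran-2(5H)-one (racemic) | COC1=C(C)C(=O)OC1(Br)CBr | intermediate
21 | (5Z)-5-(bromomethylidene)-4-methoxy-3-methylfuran-2(5H)-one | CC1=C(OC)/C(=C/Br)OC1=O | intermediate
22 | lithium tert-butyl boronate complex of 13 | [Li+].CC(C)(C)[B-]1(OC(C)(C)C(C)(C)O1)[C@@H](C)CCC/C(C)=C/CC/C(C)=C/CCc1ccoc1 | intermediate
23 | [(2S,6E,10E)-13-(furan-3-yl)-6,10-dimethyltrideca-6,10-dien-2-yl]zinc chloride | Cl[Zn][C@@H](C)CCC/C(C)=C/CC/C(C)=C/CCc1ccoc1 | intermediate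
24 | O-methylvariabilin | CC1=C(OC)/C(=C/[C@@H](C)CCC/C(C)=C/CC/C(C)=C/CCc2ccoc2)OC1=O | intermediate
25 | variabilin | CC1=C(O)/C(=C/[C@@H](C)CCC/C(C)=C/CC/C(C)=C/CCc2ccoc2)OC1=O | target

Total step count: 13. Longest linear sequence: 8 steps (1, 3, 4, 5, 6, 7, 12, 13) from geranyl acetate.

Steps most likely to fail

Step 12. Configurational integrity at C18 may erode during the boron-to-zinc transfer. β-Hydride elimination and re-insertion at palladium may also move the metal along the chain before reductive elimination. The fallback sets out from 13 and comes back at 24. It makes the same C18–C20 bond by a one-carbon Matteson homologation. Compound 13 is treated with LiCHCl2 (CH2Cl2, n-BuLi, THF, −100 °C, then rt), so that C18 migrates from boron to carbon with retention and gives the α-chloroboronic ester F1. Oxidation with H2O2 and NaOH should collapse it to the aldehyde F2. Purchased 3-methyltetronic acid F3 is O-methylated as in step 9 to 4-methoxy-3-methylfuran-2(5H)-one F4. Its C5 lithium dienolate (LDA, THF, −78 °C) adds to F2 to give the aldol adduct F5. Mesylation (MsCl, Et3N) gives the mesylate F6, and elimination with DBU should give 24, the Z-alkene being the more stable one.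

Step 10. Hydrogen abstraction from the C3 methyl group may compete, and the 5-methylidene product may polymerise during handling. The fallback sets out from 17 and comes back at 19. It replaces the radical step by an ionic one. Compound 17 is deprotonated at C5 (LDA, THF, −78 °C) and trapped with PhSeBr to give the selenide F7. Oxidation with H2O2 at 0 °C gives the selenoxide F8, which should undergo syn-elimination towards the methyl group at or below room temperature.

Step 3. The reactive furylmethyl Grignard reagent may attack the acetate carbonyl (deacetylation) in place of allylic substitution. The fallback sets out from 4 and comes back at 6. It reverses the order of coupling and oxidation. The Grignard reagent 5 made from 4 is coupled (Li2CuCl4 cat., THF) with purchased geranyl bromide F9 to give dendrolasin F10. The allylic oxidation of step 1 (SeO2 cat., t-BuOOH) is then run on F10, whose terminal isopropylidene group is the most reactive alkene.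

Further compounds
F1 | step 12 | 2-[(2S,6E,10E)-1-chloro-13-(furan-3-yl)-2,6,10-trimethyltrideca-6,10-dien-1-yl]-4,4,5,5-tetramethyl-1,3,2-dioxaborolane (epimers at C1) | ClC(B1OC(C)(C)C(C)(C)O1)[C@@H](C)CCC/C(C)=C/CC/C(C)=C/CCc1ccoc1
F2 | step 12 | (2S,6E,10E)-13-(furan-3-yl)-2,6,10-trimethyltrideca-6,10-dienal | O=C[C@@H](C)CCC/C(C)=C/CC/C(C)=C/CCc1ccoc1
F3 | step 12 | 3-methyltetronic acid (purchased) | CC1=C(O)COC1=O
F4 | step 12 | 4-methoxy-3-methylfuran-2(5H)-one | COC1=C(C)C(=O)OC1
F5 | step 12 | 5-[(2S,6E,10E)-13-(furan-3-yl)-1-hydroxy-2,6,10-trimethyltrideca-6,10-dien-1-yl]-4-methoxy-3-methylfuran-2(5H)-one (diastereomer mixture) | COC1=C(C)C(=O)OC1C(O)[C@@H](C)CCC/C(C)=C/CC/C(C)=C/CCc1ccoc1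
F6 | step 12 | methanesulfonate of F5 | COC1=C(C)C(=O)OC1C(OS(C)(=O)=O)[C@@H](C)CCC/C(C)=C/CC/C(C)=C/CCc1ccoc1
F7 | step 10 | 4-methoxy-3,5-dimethyl-5-(phenylselanyl)furan-2(5H)-one (racemic) | COC1=C(C)C(=O)OC1(C)[Se]c1ccccc1
F8 | step 10 | 4-methoxy-3,5-dimethyl-5-(phenylseleninyl)furan-2(5H)-one | COC1=C(C)C(=O)OC1(C)[Se](=O)c1ccccc1
F9 | step 3 | geranyl bromide (purchased) | CC(C)=CCC/C(C)=C/CBr
F10 | step 3 | dendrolasin, 3-[(3E)-4,8-dimethylnona-3,7-dien-1-yl]furan | CC(C)=CCC/C(C)=C/CCc1ccoc1
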